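## Structural features

Giganteone A is an achiral, unsymmetrical dimer of two diarylnonanoid halves: four benzene rings, two ketone-bearing nine-carbon chains and one biaryl bond, with no stereocentre and no ring other than the four arenes. Ring A is a 2,6-dihydroxyphenyl ketone (C1 acyl, C2 and C6 hydroxyl) whose C3 carries ring B; its acyl chain, C(=O)(CH2)8, ends in ring C, a 3,4-dihydroxyphenyl group. Ring B is a catechol (C4 and C5 hydroxyl, C3 and C6 hydrogen) bonded through C2 to ring A and through C1 to a (CH2)8C(=O) chain that ends in ring D, a second 2,6-dihydroxyphenyl ketone. Eight free phenols, among them two air- and base-sensitive catechols and two ortho,ortho'-dihydroxyaryl ketones, make the final compound fragile, so every phenol should stay masked until the last step. The real difficulty is ring A, with four contiguous substituents (oxygen, acyl, oxygen, aryl on C6, C1, C2, C3) next to a biaryl bond between two electron-rich rings, together with the need to tell two very similar halves apart. The key step exploits two facts: the six carbons of ring B divide into three two-carbon pieces (C1/C6, C2/C3, C4/C5), and the first chain carbon on C1 of ring B lies within reach of the ring A C2 oxygen. Joined as an ester, these atoms form a diyne whose cyclotrimerisation with a symmetric alkyne writes ring B and a lactone in one operation.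

## Logic of the disconnections

**31 ⇒ 30.** Seven O–H bonds of 31 are traced back to O–CH3 bonds. Methyl ethers are the only phenol masks that pass unchanged through ylide, hydride, aryllithium and boron Lewis-acid chemistry, and the arene building blocks 1, 21 and 24 can be bought with them in place. The gain is that no catechol and no dihydroxyaryl ketone is exposed before the end. The forward step must cleave ketone-flanked and catechol ethers alike in one exhaustive Lewis-acid treatment that leaves both ketones alone.

**30 ⇒ 23 + 27 (through 28 and 29).** The bond between ring A C1 and its ketone carbon is cut. C1 is the only free position ortho to the ring A C2 hydroxyl of 23, and that hydroxyl is released at no cost when the lactone is opened; it can hold a boron atom that delivers the acyl group. The cut removes the whole ring C arm and leaves a biaryl with a single arm. The forward step must acylate a crowded carbon between two oxygens and must avoid ring A C5, the electronically preferred site of an untemplated Friedel–Crafts reaction.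

**27 ⇒ 26 ⇒ 24 + 25.** The C8–C9 bond of the ring C chain is first raised to a triple bond, and the bond between ring C and C9 is then cut. An aryl–alkyne bond is among the most dependable carbon–carbon bonds to form, and both pieces, the iodide 24 and the nine-carbon acid 25, can be bought. The gain is that two commercial compounds carry every carbon of the arm. The demand is a coupling that tolerates the free acid, followed by complete hydrogenation of the triple bond.

**23 ⇒ 20 + 21 (through 22), and 20 ⇒ 19.** The bond between ring D C1 and its ketone carbon is cut. The carbon between the two methoxy groups of 21 is its most acidic position, so ring D can arrive as the aryllithium 22, which a Friedel–Crafts reaction could never place there. The gain is that ring D is a cheap symmetric arene. The demand is an acyl donor that stops at the ketone stage, hence the amide 20, made from acid 19.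

**19 ⇒ 18 ⇒ 14 + 16 (through 17), and 16 ⇒ 15.** The bond between the first and second carbon of the ring B arm is cut as a double bond. The first carbon is the lactol carbon of 14, a masked aldehyde, and the salt 16, made in one step from 15, supplies the other eight carbons. The gain is that the arm shrinks to one carbon held in a ring, and the olefination frees the ring A C2 hydroxyl needed later. The demand is an olefination of a lactol in the presence of its own phenoxide and a carboxylate, then hydrogenation.

**14 ⇒ 13 ⇒ 12 ⇒ 11.** No skeletal bond is cut: the lactol is raised to the lactone, two O–CH3 bonds are removed, and the two C–O bonds at ring B C4 and C5 are exchanged for C–B bonds. Boron is the form in which a cyclotrimerisation can carry a latent hydroxyl. The gain is that 11 is the direct product of the key step. The demand is oxidation of two adjacent C–B bonds without damage to the lactone, and a reduction that stops at the lactol.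

**11 ⇒ 6 + 10.** Three bonds of ring B are cut at once: C1–C2, C3–C4 and C5–C6. The ester tether in 6 holds the future carbonyl carbon and ring A on neighbouring ring B carbons, and the symmetric alkyne 10 can only place boron on C4 and C5. The gain is the loss of two rings and of any biaryl coupling: the biaryl bond already exists in 6 as an aryl–alkyne bond. The demand is a cobalt-mediated cross-cyclotrimerisation that outruns homo-oligomerisation of 6.

**6 ⇒ 4 + 5, and 4 ⇒ 3 ⇒ 1 + 2.** The ester C–O bond is cut, then the aryl–alkyne bond. A phenol and an acid are joined under neutral dehydrating conditions, and an aryl iodide with a silyl-capped alkyne is the most reliable way to an ortho-ethynylphenol. The gain is three small commercial compounds (1, 2, 5). The demand is that the C-silyl group be removed before the base-sensitive ester 6 exists, and that 4 be handled without cyclisation onto its own alkyne.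

**10 ⇒ 7 + 8 (through 9).** Both C–B bonds are cut. The dilithiated two-carbon unit 9 forms in the flask from 7 and is trapped by two equivalents of the boron electrophile 8. The gain is a one-flask preparation from bulk chemicals. The demand is careful low-temperature handling of the metalation.

## Other disconnections considered

**Alternative 1:** Ring A is grown last by cutting its C6–C1 and C2–C3 bonds (and, formally, C5–C6). In the forward step the 2-arylcyclobutenone A2, which already carries ring B and the complete ring D arm, is heated with the 1-ethoxyalkyne A3. Ring opening to a vinylketene, [2+2] addition to the electron-rich alkyne, a second ring opening, a six-electron ring closure and tautomerisation should give the phenol A1. A1 carries the silyloxy carbon on C1, ethoxy on C2, ring B on C3 and the new hydroxyl on C6.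
- In its favour: all four contiguous substituents of ring A are set by the regiochemistry of a pericyclic cascade. The acyl carbon arrives between the two oxygens without substitution at a crowded arene position. On this point it is better than the chosen plan, whose step 16 must force an acyl group into that position. It needs no metal, and like the chosen plan it does not couple two arenes in the key step.
- Against it here: A2 is a sensitive four-membered enone whose aryl group bears an ortho chain and a ketone; it needs its own coupling of ring B to a four-carbon building block after the ring D arm is complete. A3 is a thermally labile ynol ether with a propargylic silyloxy group and can fragment by a retro-ene path near the benzannulation temperature. A1 still needs desilylation, oxidation and cleavage of one ethyl and six methyl ethers.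
- Comparison: on structure the two plans are complementary (one writes ring A, the other ring B). On mechanism they are equals: both make a benzene ring of fixed regiochemistry from small unsaturated pieces, one thermally and one on cobalt. On step economy the alternative is expected to be no shorter, because both partners are long linear constructs, and a failed key step would cost far more advanced material.

**Alternative 2:** The biaryl bond C3(ring A)–C2(ring B) and the lactone C–O bond are cut. In the forward step resorcinol A5 and 2-bromo-4,5-dimethoxybenzoic acid A6 are heated with CuSO4 in aqueous NaOH. Copper-mediated C-arylation of the resorcinol dianion at its 4-position, followed by spontaneous lactonisation, should give 3-hydroxy-8,9-dimethoxy-6H-benzo[c]chromen-6-one A4. One O-methylation would convert A4 into 13.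
- In its favour: two cheap commercial compounds, one step, water as solvent, and a long-established reaction on exactly this substrate class. Two steps would replace steps 1 to 7 of the chosen route. In step economy and in certainty it is clearly the better plan.
- Against it: the modest efficiency usual for such condensations, the need for excess A5, competing loss of bromine from A6, and possible minor arylation between the two hydroxyls of A5. None of these is structural.
- Comparison: on structure the plans are equal from 13 onward (the same steps 8 to 17). On mechanism, an Ullmann-type arylation makes the biaryl bond directly, whereas the cyclotrimerisation avoids biaryl coupling and builds ring B from three alkynes. The chosen plan allows other ring B substituents through the choice of monoyne. The free hydroxyl of A4 equals the chosen plan in freedom to choose the ring A ether. For this single target Alternative 2 is shorter; the cyclotrimerisation is kept for its modularity.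

**Alternative 3:** The ring A ketone is cut on both sides of its carbonyl carbon. This gives the aryl iodide A8, carbon monoxide A11 and the B-alkyl-9-borabicyclo[3.3.1]nonane A9. In the forward step, with PdCl2(dppf) and K3PO4, oxidative addition of A8 to zerovalent palladium, insertion of A11, transfer of the primary alkyl group from boron and reductive elimination should give the ketone A7. The terminal alkene of A7 could then be hydroborated and coupled in the same way with 2-iodo-1,3-dimethoxybenzene A10 to make the ring D ketone.
- In its favour: the ketone position is fixed by the iodide, so no regiochemical question, free phenol or strong Lewis acid arises. On this point it is better than step 16 of the chosen plan. Both hindered ketones come from one mild, convergent reaction type. The protecting-group scheme (all methyl ethers, one final cleavage) equals that of the chosen plan.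
- Against it here: A8 is a di-ortho-methoxy, electron-rich iodide, so oxidative addition is slow and the aroylpalladium is crowded. Direct alkyl–aryl coupling without A11 and loss of iodine would compete. Hydroboration of A7 must spare the new ketone, and pressurised A11 is a hazard. A8 also needs a biaryl cross-coupling and an iodination between two methoxy groups, so the biaryl problem is moved, not solved.
- Comparison: on structure the plans are complementary and could be merged (this one addresses the ketones; the chosen key step addresses ring B and the biaryl bond). On mechanism, migratory insertion on palladium stands against cyclotrimerisation on cobalt. On step economy the two are about equal: two three-component couplings would replace steps 12, 13 and 16 but need an iodination and alkene-bearing building blocks.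

Key step: step 5

**Remarks on the chemistry**
- The structures of 6, 10 and 11 map atom by atom onto 31 and need no correction. The C3 methoxy of 11 is the ring A C6 oxygen, O5 the ring A C2 oxygen, C4 ring A C1, C6 the first carbon of the ring B arm, and C8/C9 ring B C5/C4.
- Precursor design: the C-silyl group is removed before the ester is formed, because an aryl propiolate would not survive methoxide or fluoride, and 6 is added slowly to an excess of 10.
- The alkene geometry of 18 and the racemic lactol carbon of 14 are without consequence, since 31 is achiral.

## Route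

Step 1
Reactants: 1 2-iodo-5-methoxyphenol; 2 ethynyltrimethylsilane
Product: 3 5-methoxy-2-[(trimethylsilyl)ethynyl]phenol
Conditions: PdCl2(PPh3)2 (2 mol%), CuI (4 mol%), Et3N, THF, rt
Reagents that add atoms: none
Why: Sonogashira coupling: the aryl iodide adds to zerovalent palladium at room temperature and the copper acetylide of 2 transmetalates; the silyl cap and the low temperature keep the ortho-hydroxyl from adding to the alkyne and stop alkyne dimerisation.

Step 2
Reactants: 3 5-methoxy-2-[(trimethylsilyl)ethynyl]phenol
Product: 4 2-ethynyl-5-methoxyphenol
Conditions: K2CO3 (0.5 equiv), MeOH, 0 °C to rt, 1 h; pH 6 phosphate buffer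
Reagents that add atoms: none
Why: Methoxide-induced C(sp)–Si protodesilylation is fast at 0 °C, well below the temperature at which an ortho-ethynylphenoxide closes to a benzofuran. It precedes esterification because the aryl propiolate of step 3 would not survive methoxide or fluoride; 4 is used at once.

Step 3
Reactants: 4 2-ethynyl-5-methoxyphenol; 5 prop-2-ynoic acid
Product: 6 2-ethynyl-5-methoxyphenyl prop-2-ynoate
Conditions: DCC (1.2 equiv), DMAP (2 mol%), CH2Cl2, −20 to 0 °C
Reagents that add atoms: none
Why: Steglich esterification: the O-acylisourea of 5 acylates the phenol, the only nucleophile present; low temperature and a mere trace of DMAP suppress conjugate addition of the phenol to the ynoate.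

Step 4
Reactants: 7 trichloroethene; 8 2-isopropoxy-4,4,5,5-tetramethyl-1,3,2-dioxaborolane
Product: 10 1,2-bis(4,4,5,5-tetramethyl-1,3,2-dioxaborolan-2-yl)ethyne, via dilithioethyne 9 (not isolated)
Conditions: n-BuLi (3 equiv), Et2O, −78 °C to rt; then 8 (2 equiv in all), −78 °C to rt; then HCl in Et2O (2 equiv), −78 °C to rt
Reagents that add atoms: 2-isopropoxy-4,4,5,5-tetramethyl-1,3,2-dioxaborolane (the second equivalent of 8), CC(C)OB1OC(C)(C)C(C)(C)O1
Why: Deprotonation, β-elimination and two chlorine–lithium exchanges convert 7 into 9, each carbanion end of which adds to the boron of one molecule of 8; anhydrous HCl then removes isopropoxide from the bis-borate. This is the established preparation of 1,2-diborylalkynes.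

Step 5
Reactants: 6 2-ethynyl-5-methoxyphenyl prop-2-ynoate; 10 1,2-bis(4,4,5,5-tetramethyl-1,3,2-dioxaborolan-2-yl)ethyne
Product: 11 3-methoxy-8,9-bis(4,4,5,5-tetramethyl-1,3,2-dioxaborolan-2-yl)-6H-benzo[c]chromen-6-one
Conditions: CpCo(CO)2 (20 mol%), 10 (3 equiv), degassed toluene, reflux, visible-light irradiation (tungsten lamp); 6 in toluene added by syringe pump over 10 h
Reagents that add atoms: none
Why: Proposed new method: loss of CO from CpCo(CO)2 under light and heat frees a monovalent CpCo fragment that binds both alkynes of 6; oxidative coupling then gives a trivalent cobaltacyclopentadiene in which the bond between the two internal alkyne carbons (C1–C2 of ring B) is made, and the six-membered pyranone ring is thereby closed as a ring fused to the metallacycle. The two cobalt-bound carbons are the former terminal CH groups, so the metal stays open enough for 10 to coordinate; insertion (or a formal [4+2] addition to the metallacycle) forms C3–C4 and C5–C6, and reductive elimination closes ring B as a benzene ring and returns monovalent cobalt. The closest known reaction type is the cobalt- or ruthenium-catalysed [2+2+2] cocyclisation of carbon-, ether- or amine-tethered α,ω-diynes with alkynylboronates; what lacks precedent is the combination of an aryl propiolate ester tether with a 1,2-diborylalkyne. No stereocentre is formed. The step needs chemoselectivity for cross- over homo-cyclotrimerisation: the first C–C bond is intramolecular, slow addition keeps 6 at a low stationary concentration, and 10 is too hindered to trimerise alone, so it can be used in excess and recovered. Regiochemistry cannot go wrong, because the tether fixes the carbonyl carbon beside the ring A-bearing carbon and the symmetry of 10 puts boron on C4 and C5 only. The ester must reach its less favoured s-cis conformation before both alkynes can meet on cobalt, which is why the reaction is run at reflux. Ester, aryl ether and pinacol boronate groups are expected to be inert toward the CpCo species.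

Step 6
Reactants: 11 3-methoxy-8,9-bis(4,4,5,5-tetramethyl-1,3,2-dioxaborolan-2-yl)-6H-benzo[c]chromen-6-one
Product: 12 8,9-dihydroxy-3-methoxy-6H-benzo[c]chromen-6-one
Conditions: NaBO3·4H2O (6 equiv), THF/H2O (1:1), rt, 3 h; then 1 M HCl
Reagents that add atoms: sodium perborate (NaBO3·4H2O), [Na+].[Na+].O[B-]1(O)OO[B-](O)(O)OO1
Why: Peroxoborate adds to each boron and the aryl group migrates from boron to oxygen at the same carbon (ipso-oxidation), so the two C–B bonds become the C4 and C5 oxygens of ring B. Perborate is only weakly basic, and any lactone that opens recloses on acidification.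

Step 7
Reactants: 12 8,9-dihydroxy-3-methoxy-6H-benzo[c]chromen-6-one
Product: 13 3,8,9-trimethoxy-6H-benzo[c]chromen-6-one
Conditions: MeI (3 equiv), K2CO3 (3 equiv), acetone, 55 °C
Reagents that add atoms: iodomethane, CI
Why: Williamson methylation of the two catechol hydroxyls; anhydrous carbonate does not open the aryl lactone. The methyl ethers match all other phenol masks and fall together in step 17.

Step 8
Reactants: 13 3,8,9-trimethoxy-6H-benzo[c]chromen-6-one
Product: 14 3,8,9-trimethoxy-6H-benzo[c]chromen-6-ol (racemic lactol)
Conditions: i-Bu2AlH (1.15 equiv), CH2Cl2, −78 °C; aq. KNaC4H4O6 (potassium sodium tartrate)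
Reagents that add atoms: none
Why: At −78 °C one hydride adds to the lactone carbonyl and the aluminium hemiacetal persists until work-up, so the reduction stops at the lactol. The new hemiacetal carbon is racemic and disappears in step 10.

Step 9
Reactants: 15 8-bromooctanoic acid
Product: 16 (7-carboxyheptyl)triphenylphosphonium bromide
Conditions: PPh3 (1.05 equiv), MeCN, reflux, 48 h
Reagents that add atoms: triphenylphosphine, c1ccc(cc1)P(c1ccccc1)c1ccccc1
Why: SN2 quaternisation of the phosphine by the primary bromide; the free acid does not interfere.

Step 10
Reactants: 14 3,8,9-trimethoxy-6H-benzo[c]chromen-6-ol; 16 (7-carboxyheptyl)triphenylphosphonium bromide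
Product: 18 (Z)-9-[2-(2-hydroxy-4-methoxyphenyl)-4,5-dimethoxyphenyl]non-8-enoic acid, via carboxylate ylide 17 (not isolated)
Conditions: 16 (3 equiv), KOt-Bu (6 equiv), THF, 0 °C; then 14, 0 °C to rt; 1 M HCl to pH 3–4 at 0 °C
Reagents that add atoms: none
Why: Lactol Wittig olefination: base opens 14 to the phenoxide aldehyde, which the unstabilised ylide traps while its carboxylate end stays inert. The Z alkene is expected to predominate, but the geometry is erased in step 11; the step also frees the ring A C2 hydroxyl needed in step 16.

Step 11
Reactants: 18 (Z)-9-[2-(2-hydroxy-4-methoxyphenyl)-4,5-dimethoxyphenyl]non-8-enoic acid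
Product: 19 9-[2-(2-hydroxy-4-methoxyphenyl)-4,5-dimethoxyphenyl]nonanoic acid
Conditions: H2 (1 atm), Pd/C (10%), EtOAc, rt
Reagents that add atoms: none
Why: Heterogeneous hydrogenation of a 1,2-disubstituted styrene-type alkene; aryl ethers, phenol and acid are inert under these conditions.

Step 12
Reactants: 19 9-[2-(2-hydroxy-4-methoxyphenyl)-4,5-dimethoxyphenyl]nonanoic acid
Product: 20 9-[2-(2-hydroxy-4-methoxyphenyl)-4,5-dimethoxyphenyl]-N-methoxy-N-methylnonanamide
Conditions: MeNHOMe·HCl (1.5 equiv), EDC·HCl (1.5 equiv), HOBt (1.2 equiv), i-Pr2NEt (3 equiv), CH2Cl2, rt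
Reagents that add atoms: N,O-dimethylhydroxylamine hydrochloride, CNOC.Cl
Why: Carbodiimide coupling through the hydroxybenzotriazole ester gives the Weinreb amide; the amine is far more nucleophilic than the hindered phenol, so no protection is needed.

Step 13
Reactants: 20 9-[2-(2-hydroxy-4-methoxyphenyl)-4,5-dimethoxyphenyl]-N-methoxy-N-methylnonanamide; 21 1,3-dimethoxybenzene
Product: 23 1-(2,6-dimethoxyphenyl)-9-[2-(2-hydroxy-4-methoxyphenyl)-4,5-dimethoxyphenyl]nonan-1-one, via (2,6-dimethoxyphenyl)lithium 22 (not isolated)
Conditions: 21 (4 equiv), n-BuLi (3.8 equiv), THF, 0 °C to rt, 2 h; then 20, −78 to 0 °C; aq. NH4Cl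
Reagents that add atoms: none
Why: Directed ortho-lithiation of 21 occurs between the two methoxy groups; one equivalent of 22 deprotonates the phenol and a further one adds to the Weinreb amide, whose chelated tetrahedral intermediate prevents a second addition. The ketone carbon thus lands between the two ring D oxygens, a position Friedel–Crafts chemistry cannot reach.

Step 14
Reactants: 24 4-iodo-1,2-dimethoxybenzene; 25 non-8-ynoic acid
Product: 26 9-(3,4-dimethoxyphenyl)non-8-ynoic acid
Conditions: PdCl2(PPh3)2 (2 mol%), CuI (4 mol%), Et3N (4 equiv), THF, rt to 45 °C; 1 M HCl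
Reagents that add atoms: none
Why: Sonogashira coupling: the aryl iodide adds to zerovalent palladium and the copper acetylide of 25 transmetalates while the acid is carried along as its triethylammonium salt. The carboxylate cannot add to its own alkyne, since that would require a nine- or ten-membered ring.

Step 15
Reactants: 26 9-(3,4-dimethoxyphenyl)non-8-ynoic acid
Product: 27 9-(3,4-dimethoxyphenyl)nonanoic acid
Conditions: H2 (1 atm), Pd/C (10%), EtOAc, rt
Reagents that add atoms: none
Why: Heterogeneous hydrogenation takes the aryl alkyne through the styrene to the saturated chain; aryl ethers and the acid are inert under these conditions.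

Step 16
Reactants: 23 1-(2,6-dimethoxyphenyl)-9-[2-(2-hydroxy-4-methoxyphenyl)-4,5-dimethoxyphenyl]nonan-1-one; 27 9-(3,4-dimethoxyphenyl)nonanoic acid
Product: 30 9-(3,4-dimethoxyphenyl)-1-{3-[2-[9-(2,6-dimethoxyphenyl)-9-oxononyl]-4,5-dimethoxyphenyl]-2-hydroxy-6-methoxyphenyl}nonan-1-one, via 9-(3,4-dimethoxyphenyl)nonanoyl chloride 28 (not isolated), via aryloxydichloroborane 29 (not isolated)
Conditions: 27, (COCl)2 (1.2 equiv), DMF (cat.), CH2Cl2, 0 °C to rt, then evaporation; 23, BCl3 (2.5 equiv), ClCH2CH2Cl, 0 °C, then crude 28 (1.5 equiv), 70 °C; 2 M aq. HCl, rt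
Reagents that add atoms: none
Why: BCl3-templated ortho-acylation of a phenol, a Friedel–Crafts acylation delivered through the aryloxydichloroborane 29: the boron-bound acyl chloride can only reach an ortho carbon, and ring A C1 is the sole free ortho position, so the electronically favoured C5 is avoided and the product stays as a boron chelate until hydrolysis. Methyl groups beside the ketones that are lost here do no harm, because step 17 removes them all.

Step 17
Reactants: 30 9-(3,4-dimethoxyphenyl)-1-{3-[2-[9-(2,6-dimethoxyphenyl)-9-oxononyl]-4,5-dimethoxyphenyl]-2-hydroxy-6-methoxyphenyl}nonan-1-one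
Product: 31 giganteone A
Conditions: BBr3 (12 equiv), CH2Cl2, −78 °C to rt; MeOH then H2O, under argon
Reagents that add atoms: none
Why: BBr3 coordinates each ether oxygen and bromide removes the methyl group by SN2; the ketone-flanking ethers go first through chelation and the catechol ethers follow with excess reagent at room temperature. Hydrolysis of the borates under inert gas should release all eight phenols without exposing them to base or oxidant.

## Compound list

1 | 2-iodo-5-methoxyphenol | COc1ccc(I)c(O)c1 | starting material
2 | ethynyltrimethylsilane | C#C[Si](C)(C)C | starting material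
3 | 5-methoxy-2-[(trimethylsilyl)ethynyl]phenol | COc1ccc(C#C[Si](C)(C)C)c(O)c1 | intermediate
4 | 2-ethynyl-5-methoxyphenol | COc1ccc(C#C)c(O)c1 | intermediate
5 | prop-2-ynoic acid (propiolic acid) | C#CC(=O)O | starting material
6 | 2-ethynyl-5-methoxyphenyl prop-2-ynoate | C#CC(=O)Oc1cc(OC)ccc1C#C | intermediate
7 | trichloroethene | ClC=C(Cl)Cl | starting material
8 | 2-isopropoxy-4,4,5,5-tetramethyl-1,3,2-dioxaborolane | CC(C)OB1OC(C)(C)C(C)(C)O1 | starting material
9 | dilithioethyne | [Li]C#C[Li] | intermediate (not isolated)
10 | 1,2-bis(4,4,5,5-tetramethyl-1,3,2-dioxaborolan-2-yl)ethyne | CC1(C)OB(C#CB2OC(C)(C)C(C)(C)O2)OC1(C)C | intermediate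
11 | 3-methoxy-8,9-bis(4,4,5,5-tetramethyl-1,3,2-dioxaborolan-2-yl)-6H-benzo[c]chromen-6-one | COc1ccc2c(c1)oc(=O)c1cc(B3OC(C)(C)C(C)(C)O3)c(B3OC(C)(C)C(C)(C)O3)cc12 | intermediate
12 | 8,9-dihydroxy-3-methoxy-6H-benzo[c]chromen-6-one | COc1ccc2c(c1)oc(=O)c1cc(O)c(O)cc12 | intermediate
13 | 3,8,9-trimethoxy-6H-benzo[c]chromen-6-one | COc1ccc2c(c1)oc(=O)c1cc(OC)c(OC)cc12 | intermediate
14 | 3,8,9-trimethoxy-6H-benzo[c]chromen-6-ol (racemic) | COc1ccc2-c3cc(OC)c(OC)cc3C(O)Oc2c1 | intermediate
15 | 8-bromooctanoic acid | OC(=O)CCCCCCCBr | starting material
16 | (7-carboxyheptyl)triphenylphosphonium bromide | OC(=O)CCCCCCC[P+](c1ccccc1)(c1ccccc1)c1ccccc1.[Br-] | intermediate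
17 | potassium 8-(triphenyl-λ5-phosphanylidene)octanoate (carboxylate ylide) | [K+].[O-]C(=O)CCCCCCC=P(c1ccccc1)(c1ccccc1)c1ccccc1 | intermediate (not isolated)
18 | (Z)-9-[2-(2-hydroxy-4-methoxyphenyl)-4,5-dimethoxyphenyl]non-8-enoic acid (Z expected as major isomer) | COc1ccc(-c2cc(OC)c(OC)cc2/C=C\CCCCCCC(=O)O)c(O)c1 | intermediate
19 | 9-[2-(2-hydroxy-4-methoxyphenyl)-4,5-dimethoxyphenyl]nonanoic acid | COc1ccc(-c2cc(OC)c(OC)cc2CCCCCCCCC(=O)O)c(O)c1 | intermediate
20 | 9-[2-(2-hydroxy-4-methoxyphenyl)-4,5-dimethoxyphenyl]-N-methoxy-N-methylnonanamide | COc1ccc(-c2cc(OC)c(OC)cc2CCCCCCCCC(=O)N(C)OC)c(O)c1 | intermediate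
21 | 1,3-dimethoxybenzene | COc1cccc(OC)c1 | starting material
22 | (2,6-dimethoxyphenyl)lithium | [Li]c1c(OC)cccc1OC | intermediate (not isolated)
23 | 1-(2,6-dimethoxyphenyl)-9-[2-(2-hydroxy-4-methoxyphenyl)-4,5-dimethoxyphenyl]nonan-1-one | COc1ccc(-c2cc(OC)c(OC)cc2CCCCCCCCC(=O)c2c(OC)cccc2OC)c(O)c1 | intermediate
24 | 4-iodo-1,2-dimethoxybenzene | COc1ccc(I)cc1OC | starting material
25 | non-8-ynoic acid | C#CCCCCCCC(=O)O | starting material
26 | 9-(3,4-dimethoxyphenyl)non-8-ynoic acid | COc1ccc(C#CCCCCCCC(=O)O)cc1OC | intermediate
27 | 9-(3,4-dimethoxyphenyl)nonanoic acid | COc1ccc(CCCCCCCCC(=O)O)cc1OC | intermediate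
28 | 9-(3,4-dimethoxyphenyl)nonanoyl chloride | COc1ccc(CCCCCCCCC(=O)Cl)cc1OC | intermediate (not isolated)
29 | dichloro{2-[2-[9-(2,6-dimethoxyphenyl)-9-oxononyl]-4,5-dimethoxyphenyl]-5-methoxyphenoxy}borane | COc1ccc(-c2cc(OC)c(OC)cc2CCCCCCCCC(=O)c2c(OC)cccc2OC)c(OB(Cl)Cl)c1 | intermediate (not isolated)
30 | 9-(3,4-dimethoxyphenyl)-1-{3-[2-[9-(2,6-dimethoxyphenyl)-9-oxononyl]-4,5-dimethoxyphenyl]-2-hydroxy-6-methoxyphenyl}nonan-1-one | COc1ccc(-c2cc(OC)c(OC)cc2CCCCCCCCC(=O)c2c(OC)cccc2OC)c(O)c1C(=O)CCCCCCCCc1ccc(OC)c(OC)c1 | intermediate
31 | giganteone A, 1-{3-[2-[9-(2,6-dihydroxyphenyl)-9-oxononyl]-4,5-dihydroxyphenyl]-2,6-dihydroxyphenyl}-9-(3,4-dihydroxyphenyl)nonan-1-one | O=C(CCCCCCCCc1cc(O)c(O)cc1-c1ccc(O)c(C(=O)CCCCCCCCc2ccc(O)c(O)c2)c1O)c1c(O)cccc1O | target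

## Step count and least certain steps

Total step count: 17. Longest linear sequence: 13 steps, from 1 to 31 through steps 1, 2, 3, 5, 6, 7, 8, 10, 11, 12, 13, 16 and 17. Steps 4, 9, 14 and 15 are side branches.

**Step 5 (key step).** The most likely failure is homo-oligomerisation of the diyne on cobalt. The aryl ester may also fail to reach the conformation in which both alkynes bind the same metal, so that only open-chain or cyclobutadiene-type cobalt complexes form. Both follow from the ester tether, which prefers the extended conformation, and from the two unhindered terminal alkynes. The fallback uses known chemistry; it sets out from 1 and returns at 13. Methyl 2-bromo-4,5-dimethoxybenzoate F1 is converted by Miyaura borylation (bis(pinacolato)diboron, PdCl2(dppf), KOAc, dioxane, 90 °C) into methyl 4,5-dimethoxy-2-(4,4,5,5-tetramethyl-1,3,2-dioxaborolan-2-yl)benzoate F2. Suzuki–Miyaura coupling of F2 with 1 (PdCl2(dppf), K3PO4, dioxane/H2O, 90 °C) should give methyl 2-(2-hydroxy-4-methoxyphenyl)-4,5-dimethoxybenzoate F3. F3 is expected to lactonise in the same flask to 13, so steps 2 to 7 would be bypassed.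

**Step 16.** The most likely failure is acylation at ring A C5 by the untemplated Friedel–Crafts path, or simple O-acylation without carbon–carbon bond formation. The reason is that C1 is flanked by two oxygen substituents, while C5 is para to the hydroxyl and unhindered. The fallback replaces electrophilic substitution by directed lithiation; it sets out from 23 and returns at 31.
- Methylation of the phenol (MeI, K2CO3, acetone) would give 9-[2-(2,4-dimethoxyphenyl)-4,5-dimethoxyphenyl]-1-(2,6-dimethoxyphenyl)nonan-1-one F4.
- LiAlH4 reduction would mask the ketone as the racemic alcohol 9-[2-(2,4-dimethoxyphenyl)-4,5-dimethoxyphenyl]-1-(2,6-dimethoxyphenyl)nonan-1-ol F5.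
- n-BuLi (2.1 equiv) with TMEDA in THF should form the alkoxide and then lithiate ring A between its two methoxy groups. This aryllithium is trapped with 9-(3,4-dimethoxyphenyl)-N-methoxy-N-methylnonanamide F6 (from 27 by the coupling of step 12) to give racemic 9-(3,4-dimethoxyphenyl)-1-{3-[2-[9-(2,6-dimethoxyphenyl)-9-hydroxynonyl]-4,5-dimethoxyphenyl]-2,6-dimethoxyphenyl}nonan-1-one F7.
- Dess–Martin oxidation would give 9-(3,4-dimethoxyphenyl)-1-{3-[2-[9-(2,6-dimethoxyphenyl)-9-oxononyl]-4,5-dimethoxyphenyl]-2,6-dimethoxyphenyl}nonan-1-one F8.
- The BBr3 treatment of step 17, applied to F8, then gives 31.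

**Step 13.** The most likely failure is enolisation of the amide, or base-induced loss of the N-methoxy group, in place of addition. The aryllithium is hindered by two ortho substituents and strongly basic. The fallback sets out from 20 and returns at 23. Reduction with i-Bu2AlH (THF, −78 °C) gives 9-[2-(2-hydroxy-4-methoxyphenyl)-4,5-dimethoxyphenyl]nonanal F9, a far better electrophile. Addition of 22 gives racemic 1-(2,6-dimethoxyphenyl)-9-[2-(2-hydroxy-4-methoxyphenyl)-4,5-dimethoxyphenyl]nonan-1-ol F10. Oxidation of the benzylic alcohol with MnO2 in CH2Cl2, which should spare the phenol, gives 23.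

**Step 2.** The most likely failure is 5-endo cyclisation of the ortho-ethynylphenoxide onto its own alkyne (benzofuran formation), or oligomerisation on concentration. The free phenoxide and the electron-rich terminal alkyne sit next to each other. The fallback sets out from 3 and returns at 6. The phenol of 3 is esterified first with 5 under the conditions of step 3 to give 5-methoxy-2-[(trimethylsilyl)ethynyl]phenyl prop-2-ynoate F11. The C-silyl group is then removed without base by catalysis with monovalent silver (AgNO3, 10 mol%, acetone/H2O, rt), conditions an aryl ester should tolerate.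

## Further compounds

F1 | step 5 | methyl 2-bromo-4,5-dimethoxybenzoate | COC(=O)c1cc(OC)c(OC)cc1Br
F2 | step 5 | methyl 4,5-dimethoxy-2-(4,4,5,5-tetramethyl-1,3,2-dioxaborolan-2-yl)benzoate | COC(=O)c1cc(OC)c(OC)cc1B1OC(C)(C)C(C)(C)O1
F3 | step 5 | methyl 2-(2-hydroxy-4-methoxyphenyl)-4,5-dimethoxybenzoate | COC(=O)c1cc(OC)c(OC)cc1-c1ccc(OC)cc1O
F4 | step 16 | 9-[2-(2,4-dimethoxyphenyl)-4,5-dimethoxyphenyl]-1-(2,6-dimethoxyphenyl)nonan-1-one | COc1ccc(-c2cc(OC)c(OC)cc2CCCCCCCCC(=O)c2c(OC)cccc2OC)c(OC)c1
F5 | step 16 | 9-[2-(2,4-dimethoxyphenyl)-4,5-dimethoxyphenyl]-1-(2,6-dimethoxyphenyl)nonan-1-ol (racemic) | COc1ccc(-c2cc(OC)c(OC)cc2CCCCCCCCC(O)c2c(OC)cccc2OC)c(OC)c1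
F6 | step 16 | 9-(3,4-dimethoxyphenyl)-N-methoxy-N-methylnonanamide | COc1ccc(CCCCCCCCC(=O)N(C)OC)cc1OC
F7 | step 16 | 9-(3,4-dimethoxyphenyl)-1-{3-[2-[9-(2,6-dimethoxyphenyl)-9-hydroxynonyl]-4,5-dimethoxyphenyl]-2,6-dimethoxyphenyl}nonan-1-one (racemic) | COc1ccc(-c2cc(OC)c(OC)cc2CCCCCCCCC(O)c2c(OC)cccc2OC)c(OC)c1C(=O)CCCCCCCCc1ccc(OC)c(OC)c1
F8 | step 16 | 9-(3,4-dimethoxyphenyl)-1-{3-[2-[9-(2,6-dimethoxyphenyl)-9-oxononyl]-4,5-dimethoxyphenyl]-2,6-dimethoxyphenyl}nonan-1-one | COc1ccc(-c2cc(OC)c(OC)cc2CCCCCCCCC(=O)c2c(OC)cccc2OC)c(OC)c1C(=O)CCCCCCCCc1ccc(OC)c(OC)c1
F9 | step 13 | 9-[2-(2-hydroxy-4-methoxyphenyl)-4,5-dimethoxyphenyl]nonanal | COc1ccc(-c2cc(OC)c(OC)cc2CCCCCCCCC=O)c(O)c1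
F10 | step 13 | 1-(2,6-dimethoxyphenyl)-9-[2-(2-hydroxy-4-methoxyphenyl)-4,5-dimethoxyphenyl]nonan-1-ol (racemic) | COc1ccc(-c2cc(OC)c(OC)cc2CCCCCCCCC(O)c2c(OC)cccc2OC)c(O)c1
F11 | step 2 | 5-methoxy-2-[(trimethylsilyl)ethynyl]phenyl prop-2-ynoate | C#CC(=O)Oc1cc(OC)ccc1C#C[Si](C)(C)C
A1 | alternative 1 | benzannulation product, 9-{2-[2-ethoxy-4-hydroxy-3-(1-[tert-butyl(dimethyl)silyl]oxy-9-(3,4-dimethoxyphenyl)nonyl)phenyl]-4,5-dimethoxyphenyl}-1-(2,6-dimethoxyphenyl)nonan-1-one (racemic) | CCOc1c(-c2cc(OC)c(OC)cc2CCCCCCCCC(=O)c2c(OC)cccc2OC)ccc(O)c1C(O[Si](C)(C)C(C)(C)C)CCCCCCCCc1ccc(OC)c(OC)c1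
A2 | alternative 1 | 2-{2-[9-(2,6-dimethoxyphenyl)-9-oxononyl]-4,5-dimethoxyphenyl}cyclobut-2-en-1-one | O=C1CC=C1c1cc(OC)c(OC)cc1CCCCCCCCC(=O)c1c(OC)cccc1OC
A3 | alternative 1 | tert-butyl{[11-(3,4-dimethoxyphenyl)-1-ethoxyundec-1-yn-3-yl]oxy}dimethylsilane (racemic) | CCOC#CC(O[Si](C)(C)C(C)(C)C)CCCCCCCCc1ccc(OC)c(OC)c1
A4 | alternative 2 | 3-hydroxy-8,9-dimethoxy-6H-benzo[c]chromen-6-one | COc1cc2c(cc1OC)c(=O)oc1cc(O)ccc12
A5 | alternative 2 | resorcinol | Oc1cccc(O)c1
A6 | alternative 2 | 2-bromo-4,5-dimethoxybenzoic acid | COc1cc(Br)c(cc1OC)C(=O)O
A7 | alternative 3 | 9-(3,4-dimethoxyphenyl)-1-{2,6-dimethoxy-3-[4,5-dimethoxy-2-(oct-7-en-1-yl)phenyl]phenyl}nonan-1-one | COc1ccc(-c2cc(OC)c(OC)cc2CCCCCCC=C)c(OC)c1C(=O)CCCCCCCCc1ccc(OC)c(OC)c1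
A8 | alternative 3 | 2-iodo-1,3-dimethoxy-4-[4,5-dimethoxy-2-(oct-7-en-1-yl)phenyl]benzene | COc1ccc(-c2cc(OC)c(OC)cc2CCCCCCC=C)c(OC)c1I
A9 | alternative 3 | 9-[8-(3,4-dimethoxyphenyl)octyl]-9-borabicyclo[3.3.1]nonane | COc1ccc(CCCCCCCCB2C3CCCC2CCC3)cc1OC
A10 | alternative 3 | 2-iodo-1,3-dimethoxybenzene | COc1cccc(OC)c1I
A11 | alternative 3 | carbon monoxide | [C-]#[O+]
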